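**Plan**

1. Labdane numbering is used: ring C is the pyran (O, C8, C9, C11, C12, C13), ring B is C5–C10, the acid arms are C1–C2 on C10 and C3–C4 on C5. Remark: the target is taken exactly as drawn, (5R,8R,9S,10S,13R), with rings B/C cis-fused.
2. Retrosynthesis: cut C9–C10 (ring B, the last ring) to a C9 radical and a (Z)-C10=C1 enoate; then C10–C20, C1–C2 and C1–C10 (ynoate, alkyne, aldehyde), C4–C5, the C8–O bond of ring C, and C6–C7.
3. Forward: (R)-linalool → C7 bromide → C6/C5/C10 extension → Shi epoxide → hydroxy selenide → ring C by seleniranium etherification → C4 unit on C5 → alkyne → ynoate → (Z)-enoate → ring B → saponification.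
4. Stereochemistry: C13 from (R)-linalool; C8 from the Shi epoxide, relayed with net retention; C5 from enamine organocatalysis; C10 and C9 in the ring closure.
5. Enabling feature: the C9–Se bond of ring C sits beside the fully substituted ether carbon C8, which carries the C7–C6–C5 tether to the (Z)-enoate. A C9 radical (unlike an anion) keeps the β-oxygen, and the cis ester pins C5–H in the alkene plane (allylic 1,3-strain), which fixes the face of C10 that is attacked.
6. Helpers: the PhSe group left by ring C formation is lost in the ring closure; the two methyl esters are cleaved last.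

Key step: step 11

Step 1
Reactants: 1 (R)-(−)-linalool
Product: 2 (2E,6R)-2,6-dimethylocta-2,7-diene-1,6-diol
Conditions: SeO2 (0.2 equiv), t-BuOOH (2 equiv), salicylic acid (0.1 equiv), CH2Cl2, 20 °C
Reagents that add atoms: tert-butyl hydroperoxide CC(C)(C)OO; selenium dioxide O=[Se]=O (catalytic oxygen carrier)
Why: Sharpless catalytic SeO2/t-BuOOH allylic oxidation (ene reaction then 2,3-sigmatropic shift) should hydroxylate the (E)-methyl group of the trisubstituted alkene selectively, since the vinyl group has no allylic C–H (C13 is fully substituted) and the chiral-pool centre C13 is not touched.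

Step 2
Reactants: 2 (2E,6R)-2,6-dimethylocta-2,7-diene-1,6-diol
Product: 3 (3R,6E)-8-bromo-3,7-dimethylocta-1,6-dien-3-ol
Conditions: CBr4, PPh3, CH2Cl2, −20 °C
Reagents that add atoms: carbon tetrabromide BrC(Br)(Br)Br
Why: Appel bromination should convert the unhindered primary allylic alcohol much faster than the tertiary allylic one and, run cold, keep the E geometry without allylic transposition.

Step 3
Reactants: 3 (3R,6E)-8-bromo-3,7-dimethylocta-1,6-dien-3-ol; 4 [2-(1,3-dioxolan-2-yl)ethyl]magnesium bromide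
Product: 5 (3R,6E)-10-(1,3-dioxolan-2-yl)-3,7-dimethyldeca-1,6-dien-3-ol
Conditions: 4 (2.3 equiv), Li2CuCl4 (3 mol %), THF, −20 to 0 °C
Reagents that add atoms: none
Why: Kochi–Schlosser Li2CuCl4-catalysed coupling of a primary allylic bromide with an alkyl Grignard reagent is α-selective and keeps the E alkene (one equivalent of 4 is spent on the hydroxyl group), and it installs C6, C5 and the masked aldehyde carbon C10.

Step 4
Reactants: 5 (3R,6E)-10-(1,3-dioxolan-2-yl)-3,7-dimethyldeca-1,6-dien-3-ol
Product: 6 (3R)-1-{(2R,3R)-3-[3-(1,3-dioxolan-2-yl)propyl]-3-methyloxiran-2-yl}-3-methylpent-4-en-3-ol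
Conditions: D-fructose-derived Shi ketone (0.3 equiv), Oxone (2KHSO5·KHSO4·K2SO4), K2CO3, Bu4NHSO4, MeCN/CH2(OMe)2/aq. Na2B4O7 buffer (pH 10.5), 0 °C
Reagents that add atoms: potassium peroxymonosulfate [K+].[O-]S(=O)(=O)OO
Why: Shi epoxidation by the dioxirane of the D-fructose-derived ketone should attack only the electron-rich trisubstituted (E)-alkene (not the vinyl group) through the spiro transition state and is expected to give the (R,R)-epoxide, which sets C8 by reagent control.

Step 5
Reactants: 6 (3R)-1-{(2R,3R)-3-[3-(1,3-dioxolan-2-yl)propyl]-3-methyloxiran-2-yl}-3-methylpent-4-en-3-ol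
Product: 7 (3R,6S,7R)-10-(1,3-dioxolan-2-yl)-3,7-dimethyl-6-(phenylselanyl)dec-1-ene-3,7-diol
Conditions: (PhSe)2, NaBH4, EtOH, 0 to 20 °C
Reagents that add atoms: diphenyl diselenide c1ccc(cc1)[Se][Se]c1ccccc1
Why: Epoxide opening by benzeneselenolate (Sharpless–Lauer conditions) is an SN2 attack at the less hindered secondary C9 with inversion, which leaves the C8–O bond in place as a tertiary alcohol of unchanged configuration.

Step 6
Reactants: 7 (3R,6S,7R)-10-(1,3-dioxolan-2-yl)-3,7-dimethyl-6-(phenylselanyl)dec-1-ene-3,7-diol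
Product: 9 4-[(2R,3S,6R)-6-ethenyl-2,6-dimethyl-3-(phenylselanyl)oxan-2-yl]butanal, via pyran dioxolane 8 (not isolated)
Conditions: TsOH·H2O (0.1 equiv), CH2Cl2, −20 to 0 °C; then acetone/H2O 4:1, 40 °C
Reagents that add atoms: water O
Why: Acid should ionise the tertiary β-hydroxy selenide with selenium participation to a seleniranium ion (inversion at C8), which the C13 hydroxyl opens at the tertiary carbon in a Markovnikov six-membered etherification (second inversion, hence net retention and the 8R,13R pyran with cis methyls), after which aqueous acid hydrolyses the dioxolane.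

Step 7
Reactants: 9 4-[(2R,3S,6R)-6-ethenyl-2,6-dimethyl-3-(phenylselanyl)oxan-2-yl]butanal; 10 methyl 2-bromo-2-methylpropanoate
Product: 11 methyl (3S)-3-formyl-2,2-dimethyl-5-[(2R,3S,6R)-6-ethenyl-2,6-dimethyl-3-(phenylselanyl)oxan-2-yl]pentanoate
Conditions: (2S,5R)-2-tert-butyl-3,5-dimethylimidazolidin-4-one·TfOH (0.2 equiv), Ir(ppy)3 (1 mol %), 2,6-lutidine (2 equiv), DMF, blue LEDs, 20 °C
Reagents that add atoms: none
Why: In this MacMillan photoredox–enamine α-alkylation the tertiary α-ester radical formed from 10 by Ir(ppy)3 should add to the Re face of the (E)-enamine of 9 left open by the imidazolidinone, which sets C5 (S in 11 because the formyl group outranks C4) and forms the hindered C4–C5 bond next to a quaternary carbon.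

Step 8
Reactants: 11 methyl (3S)-3-formyl-2,2-dimethyl-5-[(2R,3S,6R)-6-ethenyl-2,6-dimethyl-3-(phenylselanyl)oxan-2-yl]pentanoate
Product: 12 methyl (3R)-3-ethynyl-2,2-dimethyl-5-[(2R,3S,6R)-6-ethenyl-2,6-dimethyl-3-(phenylselanyl)oxan-2-yl]pentanoate
Conditions: dimethyl (1-diazo-2-oxopropyl)phosphonate, K2CO3, MeOH, 0 to 20 °C
Reagents that add atoms: dimethyl (1-diazo-2-oxopropyl)phosphonate COP(=O)(OC)C(=[N+]=[N-])C(C)=O
Why: Seyferth–Gilbert homologation with the Ohira–Bestmann reagent turns the aldehyde into the terminal alkyne under mild carbonate conditions that should not epimerise C5, whose hydrogen is shielded by the neighbouring quaternary carbon.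

Step 9
Reactants: 12 methyl (3R)-3-ethynyl-2,2-dimethyl-5-[(2R,3S,6R)-6-ethenyl-2,6-dimethyl-3-(phenylselanyl)oxan-2-yl]pentanoate
Product: 14 dimethyl (4R)-4-{2-[(2R,3S,6R)-6-ethenyl-2,6-dimethyl-3-(phenylselanyl)oxan-2-yl]ethyl}-5,5-dimethylhex-2-ynedioate, via lithium acetylide 13 (not isolated)
Conditions: LDA (1.1 equiv), THF, −78 °C; then ClCO2Me, −78 to −20 °C
Reagents that add atoms: methyl chloroformate COC(=O)Cl
Why: Deprotonation of the terminal alkyne by LDA (the ester has no α-hydrogen) and C-acylation of the acetylide with methyl chloroformate gives the ynoate that carries C1 and C2.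

Step 10
Reactants: 14 dimethyl (4R)-4-{2-[(2R,3S,6R)-6-ethenyl-2,6-dimethyl-3-(phenylselanyl)oxan-2-yl]ethyl}-5,5-dimethylhex-2-ynedioate
Product: 16 dimethyl (2Z,4R)-4-{2-[(2R,3S,6R)-6-ethenyl-2,6-dimethyl-3-(phenylselanyl)oxan-2-yl]ethyl}-3,5,5-trimethylhex-2-enedioate, via alkenylcuprate 15 (not isolated)
Conditions: Me2CuLi (from CuI and 2 MeLi, 1.3 equiv), THF, −78 °C; then MeOH, −78 °C
Reagents that add atoms: lithium dimethylcuprate [Li+].C[Cu-]C
Why: syn-Carbocupration of the ynoate at −78 °C (Corey–Katzenellenbogen addition) and cold protonation place the new methyl group and hydrogen cis, which gives the (Z)-enoate with C5 and the ester on the same side.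

Step 11
Reactants: 16 dimethyl (2Z,4R)-4-{2-[(2R,3S,6R)-6-ethenyl-2,6-dimethyl-3-(phenylselanyl)oxan-2-yl]ethyl}-3,5,5-trimethylhex-2-enedioate
Product: 17 methyl 2-[(2R,4aS,5S,6R,8aR)-2-ethenyl-5-(2-methoxy-2-oxoethyl)-2,5,8a-trimethyloctahydro-2H-chromen-6-yl]-2-methylpropanoate
Conditions: Bu3SnH (1.5 equiv, syringe pump), AIBN (0.2 equiv), PhH (5 mM), 80 °C
Reagents that add atoms: none
Why: Bu3Sn• abstracts the phenylselanyl group from C9 of ring C, and the secondary C9 radical (its former configuration is erased, so any C9 epimer of 16 would converge) adds in a 6-exo-trig Giese fashion to C10 of the (Z)-β-methyl enoate four atoms away (C8, C7, C6, C5), after which the α-ester radical at C1 takes hydrogen from Bu3SnH. The closest known reaction type is the tin hydride-mediated 6-exo cyclisation of alkyl selenides or halides onto β,β-disubstituted acrylates, which builds a quaternary carbon. Ring B should close through a chair-like transition state that the CMe2CO2Me group on C5 anchors in an equatorial position, which places the C8 methyl group axial. C10 is controlled by allylic 1,3-strain: the cis ester forces C5–H into the plane of C10=C1, C6 and C4 lie on opposite faces, and the radical delivered from the C6 face puts C1 equatorial and the methyl group axial (10S). C9 is fixed by the ring fusion: bond formation with C9–C11 axial on ring B gives the cis-fused pyran with H-9 syn to the C8 methyl group (9S), whereas the trans-fused alternative would force the C8 and C13 methyl groups into a syn-diaxial contact across the ring oxygen. The step needs cyclisation to outrun premature reduction and 1,5-hydrogen transfer from C5–H, which slow addition of the stannane at high dilution and the in-plane (allylically non-activated) position of C5–H should secure, while a radical, unlike a carbanion, does not expel the β-oxygen on C8.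

Step 12
Reactants: 17 methyl 2-[(2R,4aS,5S,6R,8aR)-2-ethenyl-5-(2-methoxy-2-oxoethyl)-2,5,8a-trimethyloctahydro-2H-chromen-6-yl]-2-methylpropanoate
Product: 19 2-[(2R,4aS,5S,6R,8aR)-5-(carboxymethyl)-2-ethenyl-2,5,8a-trimethyloctahydro-2H-chromen-6-yl]-2-methylpropanoic acid, via dipotassium salt 18 (not isolated)
Conditions: KOH, ethylene glycol/H2O, 120 °C; then aq. HCl to pH 3
Reagents that add atoms: potassium hydroxide [K+].[OH-]
Why: Saponification of both methyl esters under forcing conditions (the C3 ester is neopentyl-like) and acidification give the diacid, the ether, the vinyl group and all stereocentres (none enolisable) being stable to hot alkali.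

**Compound list**

1 | (R)-(−)-linalool | C=C[C@@](O)(C)CCC=C(C)C | starting material
2 | (2E,6R)-2,6-dimethylocta-2,7-diene-1,6-diol | C=C[C@@](O)(C)CC/C=C(\C)CO | intermediate
3 | (3R,6E)-8-bromo-3,7-dimethylocta-1,6-dien-3-ol | C=C[C@@](O)(C)CC/C=C(\C)CBr | intermediate
4 | [2-(1,3-dioxolan-2-yl)ethyl]magnesium bromide | Br[Mg]CCC1OCCO1 | starting material
5 | (3R,6E)-10-(1,3-dioxolan-2-yl)-3,7-dimethyldeca-1,6-dien-3-ol | C=C[C@@](O)(C)CC/C=C(\C)CCCC1OCCO1 | intermediate
6 | (3R)-1-{(2R,3R)-3-[3-(1,3-dioxolan-2-yl)propyl]-3-methyloxiran-2-yl}-3-methylpent-4-en-3-ol | C=C[C@@](O)(C)CC[C@H]1O[C@]1(C)CCCC2OCCO2 | intermediate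
7 | (3R,6S,7R)-10-(1,3-dioxolan-2-yl)-3,7-dimethyl-6-(phenylselanyl)dec-1-ene-3,7-diol | C=C[C@@](O)(C)CC[C@H]([Se]c1ccccc1)[C@@](O)(C)CCCC2OCCO2 | intermediate
8 | 2-{3-[(2R,3S,6R)-6-ethenyl-2,6-dimethyl-3-(phenylselanyl)oxan-2-yl]propyl}-1,3-dioxolane | C=C[C@@]1(C)CC[C@H]([Se]c2ccccc2)[C@@](C)(CCCC3OCCO3)O1 | intermediate
9 | 4-[(2R,3S,6R)-6-ethenyl-2,6-dimethyl-3-(phenylselanyl)oxan-2-yl]butanal | C=C[C@@]1(C)CC[C@H]([Se]c2ccccc2)[C@@](C)(CCCC=O)O1 | intermediate
10 | methyl 2-bromo-2-methylpropanoate | COC(=O)C(C)(C)Br | starting material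
11 | methyl (3S)-3-formyl-2,2-dimethyl-5-[(2R,3S,6R)-6-ethenyl-2,6-dimethyl-3-(phenylselanyl)oxan-2-yl]pentanoate | C=C[C@@]1(C)CC[C@H]([Se]c2ccccc2)[C@@](C)(CC[C@H](C=O)C(C)(C)C(=O)OC)O1 | intermediate
12 | methyl (3R)-3-ethynyl-2,2-dimethyl-5-[(2R,3S,6R)-6-ethenyl-2,6-dimethyl-3-(phenylselanyl)oxan-2-yl]pentanoate | C=C[C@@]1(C)CC[C@H]([Se]c2ccccc2)[C@@](C)(CC[C@H](C#C)C(C)(C)C(=O)OC)O1 | intermediate
13 | lithium acetylide of 12 | C=C[C@@]1(C)CC[C@H]([Se]c2ccccc2)[C@@](C)(CC[C@H](C#C[Li])C(C)(C)C(=O)OC)O1 | intermediate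
14 | dimethyl (4R)-4-{2-[(2R,3S,6R)-6-ethenyl-2,6-dimethyl-3-(phenylselanyl)oxan-2-yl]ethyl}-5,5-dimethylhex-2-ynedioate | C=C[C@@]1(C)CC[C@H]([Se]c2ccccc2)[C@@](C)(CC[C@H](C#CC(=O)OC)C(C)(C)C(=O)OC)O1 | intermediate
15 | lithium alkenyl(methyl)cuprate from syn addition to 14 (Cu on C1, cis to the new methyl group) | C=C[C@@]1(C)CC[C@H]([Se]c2ccccc2)[C@@](C)(CC[C@H](/C(C)=C(/[Cu-]C)C(=O)OC)C(C)(C)C(=O)OC)O1.[Li+] | intermediate
16 | dimethyl (2Z,4R)-4-{2-[(2R,3S,6R)-6-ethenyl-2,6-dimethyl-3-(phenylselanyl)oxan-2-yl]ethyl}-3,5,5-trimethylhex-2-enedioate | C=C[C@@]1(C)CC[C@H]([Se]c2ccccc2)[C@@](C)(CC[C@H](/C(C)=C\C(=O)OC)C(C)(C)C(=O)OC)O1 | intermediate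
17 | methyl 2-[(2R,4aS,5S,6R,8aR)-2-ethenyl-5-(2-methoxy-2-oxoethyl)-2,5,8a-trimethyloctahydro-2H-chromen-6-yl]-2-methylpropanoate | C=C[C@@]1(C)CC[C@H]2[C@@](C)(CC(=O)OC)[C@H](C(C)(C)C(=O)OC)CC[C@@]2(C)O1 | intermediate
18 | dipotassium salt of 19 | C=C[C@@]1(C)CC[C@H]2[C@@](C)(CC(=O)[O-])[C@H](C(C)(C)C(=O)[O-])CC[C@@]2(C)O1.[K+].[K+] | intermediate
19 | 2-[(2R,4aS,5S,6R,8aR)-5-(carboxymethyl)-2-ethenyl-2,5,8a-trimethyloctahydro-2H-chromen-6-yl]-2-methylpropanoic acid (CNP0186744.1) | C=C[C@@]1(C)CC[C@H]2[C@@](C)(CC(=O)O)[C@H](C(C)(C)C(=O)O)CC[C@@]2(C)O1 | target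

**Step count and risks**

Total step count: 12. Longest linear sequence: 12 steps (from 1).

Steps most likely to fail:

1. Step 11. The C9 radical may be reduced, or may abstract the hydrogen on C5, before it closes the ring. The enoate may also lose its Z geometry by reversible addition of stannyl radicals, which would erode the facial selectivity at C10. Fallback, from 16 back to 17: oxidation of the selenide (H2O2, pyridine) and syn-elimination would give the dihydropyran F1. Dimethyldioxirane should epoxidise its ring alkene faster than the vinyl group, anti to the C8 side chain, to give the epoxide F2. Cp2TiCl (trivalent titanium, from Cp2TiCl2 and Zn; Nugent–RajanBabu opening) should open the epoxide homolytically with the titanium alkoxide on the less hindered C11 and the radical on C9. This radical closes onto the enoate in a non-chain process with no hydrogen donor present and ends as a titanium enolate, giving the C11 alcohol F3. Barton–McCombie deoxygenation through the phenyl thionocarbonate F4 (PhOC(S)Cl, pyridine; then Bu3SnH, AIBN) returns to 17; C11 is not stereogenic there.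

2. Step 7. The hindered tertiary radical may be captured slowly by the enamine, with reduction of 10 or poor facial control at C5 as the result. Fallback, from 9 back to 11: the pyrrolidine enamine of 9 would be alkylated by the radical from 10 under Et3B/air initiation (radical alkylation of an enamine, no chiral catalyst) and hydrolysed. The wanted aldehyde 11 would then be separated by chromatography from its C5 epimer F5; the two are diastereomers because C8, C9 and C13 are fixed.

3. Step 6. The seleniranium ion may be opened at C9 (five-membered ether), may lose a proton to give an alkene, or the allylic C13 alcohol may ionise. Fallback, from 5 back to 8: direct selenoetherification of the alkene with N-(phenylselanyl)phthalimide and camphorsulfonic acid in CH2Cl2 (Markovnikov, anti addition, thermodynamic control) bypasses 6 and 7. It would give 8 together with its C8,C9-diastereomer F6, to be separated by chromatography before the hydrolysis to 9.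

Further compounds

F1 | step 11 | dimethyl (2Z,4R)-4-{2-[(2R,6R)-6-ethenyl-2,6-dimethyl-3,6-dihydro-2H-pyran-2-yl]ethyl}-3,5,5-trimethylhex-2-enedioate (stereodescriptors of the ring atoms as in 16) | C=C[C@@]1(C)CC=C[C@@](C)(CC[C@H](/C(C)=C\C(=O)OC)C(C)(C)C(=O)OC)O1
F2 | step 11 | C9,C11-epoxide of F1, oxygen anti to the C8 side chain | C=C[C@@]1(C)C[C@@H]2O[C@@H]2[C@@](C)(CC[C@H](/C(C)=C\C(=O)OC)C(C)(C)C(=O)OC)O1
F3 | step 11 | C11-hydroxy derivative of 17 (hydroxyl syn to the C8 methyl group) | C=C[C@@]1(C)C[C@H](O)[C@H]2[C@@](C)(CC(=O)OC)[C@H](C(C)(C)C(=O)OC)CC[C@@]2(C)O1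
F4 | step 11 | O-phenyl thionocarbonate of F3 | C=C[C@@]1(C)C[C@H](OC(=S)Oc3ccccc3)[C@H]2[C@@](C)(CC(=O)OC)[C@H](C(C)(C)C(=O)OC)CC[C@@]2(C)O1
F5 | step 7 | methyl (3R)-3-formyl-2,2-dimethyl-5-[(2R,3S,6R)-6-ethenyl-2,6-dimethyl-3-(phenylselanyl)oxan-2-yl]pentanoate (C5 epimer of 11) | C=C[C@@]1(C)CC[C@H]([Se]c2ccccc2)[C@@](C)(CC[C@@H](C=O)C(C)(C)C(=O)OC)O1
F6 | step 6 | 2-{3-[(2S,3R,6R)-6-ethenyl-2,6-dimethyl-3-(phenylselanyl)oxan-2-yl]propyl}-1,3-dioxolane | C=C[C@@]1(C)CC[C@@H]([Se]c2ccccc2)[C@](C)(CCCC3OCCO3)O1
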